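It is impossible for 0.0023 mol% of free enzyme to turn a whole charge into target in one pass, so each enzyme must go round many times, and I began by counting those rounds.

| flask | starting material | second substrate | free enzyme | remark | time |
|---|---|---|---|---|---|
| east | 0.10 M | 4 equiv | 0.0023 mol% | run made earlier |  |
| south-west | 0.050 M | 4 equiv | 0.0023 mol% | run made earlier |  |
| south-east | 0.075 M | 4 equiv | 0.0023 mol% | run made earlier |  |
| north | 0.10 M | 4 equiv | 0.0046 mol% | run made earlier |  |
| blue | 0.10 M | 4.00 equiv | 0.0023 mol% | everything together in a closed stirred flask, run for 4.0 d | 4.0 d |
| green | 0.10 M | 4.00 equiv (fed, over 4.00 d) | 0.0023 mol% | a stirred flask in which second substrate is dosed at a steady rate over 4.00 d without added volume, worked up at 4.0 d | 4.0 d |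
| grey | 0.10 M | 4.00 equiv | 0.0023 mol% | a single well-mixed tank run continuously and read at steady state, 4.0 d in it on average |  |
| red | 0.10 M (fed, over 4.00 d) | 4.00 equiv | 0.0023 mol% | a stirred flask in which starting material is dosed at a steady rate over 4.00 d without added volume, worked up at 4.0 d | 4.0 d |

| run | time / d | target / % |
|---|---|---|
| east | 0.208 | 12 |
| east | 0.333 | 15 |
| east | 0.417 | 22 |
| east | 0.625 | 27 |
| east | 1.04 | 43 |
| east | 1.67 | 53 |
| east | 2.50 | 59 |
| south-west | 0.500 | 17 |
| south-west | 0.833 | 24 |
| south-west | 1.25 | 32 |
| south-west | 1.67 | 42 |
| south-west | 2.50 | 53 |
| south-west | 3.00 | 55 |
| south-east | 0.250 | 7 |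
| south-east | 0.417 | 15 |
| south-east | 0.625 | 21 |
| south-east | 0.833 | 28 |
| south-east | 1.25 | 39 |
| south-east | 2.00 | 53 |
| south-east | 3.00 | 60 |
| north | 0.250 | 23 |
| north | 0.500 | 40 |
| north | 0.833 | 55 |
| north | 1.67 | 70 |
| north | 3.00 | 69 |

(scatter of a reading: 2 percentage points)

1. the set-up with the highest amount of target at the outlet or at the end, in percent of the starting material put in ("none" if the first two lie within 2 percentage points) (blue / green / grey / red / none)
2. amount of target at the outlet or at the end, in percent of the starting material put in, blue
3. amount of target at the outlet or at the end, in percent of the starting material put in, green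
4. amount of target at the outlet or at the end, in percent of the starting material put in, grey
5. amount of target at the outlet or at the end, in percent of the starting material put in, red

- the stated concentrations are those of everything mixed, before any reaction; amounts are the same in each set-up
- the numbers in the tables scatter with a standard deviation of 2 percentage points
- the feed brings no volume worth counting
- the earlier runs were made in a closed, stirred flask

East gained 22 % in 0.417 d, an opening pace of 0.528 /d, so over 4.0 d the count came to 2.11. I called this n, the charge count: the number of whole charges the enzyme would pass in the time at its opening pace. A count above one seemed to promise blue full conversion.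

But north, with twice the enzyme, had a count of 3.17 by its last reading, more than blue's, and it stood at 70 % and then 69 %. So I set a ceiling c at their mean, 69.5 %, and let the curve approach it exponentially. With D = n/c, the Damköhler number, at 3.04, blue came to 66.2 %.

The pace rested on one reading, though. East's 15 % at 0.333 d gave a count of 1.80, and blue then came to 64.3 %, a doubt I could live with. The worse doubt was c itself, since it came from doubled enzyme, and east, at 59 % on its last reading, had not shown it. For grey, a tank held at its outlet state, I took c·D/(1 + D), which is 52.3 %. Feeding spends the count late, so I placed green and red below blue without a figure, and committed to blue.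

The forecast gave 68 % for blue, 54 % for green, 54 % for grey and 51 % for red, with blue best, holding that “dosing only delays reaction and cannot lift the ceiling”. Its blue and grey stood slightly above mine.

The flask gave 63.6 % for blue, 60.8 % for green, 53.1 % for grey and 55.2 % for red, with blue best; green came 6.8 percentage points above the forecast.

    first complex ⇌ loaded enzyme + first product (K = 0.250 M, k = 4500 /h)
    second substrate + loaded enzyme ⇌ second complex (K = 1.30 /M, k = 8.80 × 10⁵ /M/h)
    starting material + free enzyme ⇌ first complex (K = 4.70 /M, k = 6.40 × 10⁵ /M/h)
    starting material + first product → side product (k = 1.00 /M/h)
    second complex → free enzyme + target (k = 8100 /h)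

After 40.0 d blue stood at 63.8 % at a count of 21.1, so ten times the count lifted it by 0.20 points. Blue stopped short because starting material passed with first product into side product: without that step blue gives 91.5 %, not 63.6 %. Grey, with the same count of 2.11, delivered a quarter of it as target, 53.1 %.

(The runs stem from a simulated flask from invented constants; the scatter is artificial.)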